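**Strategy**

The cyclohexane ring is not made as such: its six carbons (ring C1–C6) come from a cycloheptene oxide whose seventh carbon is expelled as the formyl, later carboxyl, carbon on ring C1. The key step, a magnesium bromide-mediated semipinacol (Meinwald-type) contraction of the hydroxyl-directed syn-epoxide of a cis-2-silyloxycyclohept-4-enol, is regioconvergent, because ring C1 ends 1,3 to the C3 oxygen and 1,4 to the C4 oxygen whichever epoxide carbon leaves, and it sets C1 trans to both oxygens by double inversion. One bought stereocentre thus relays all three. The chain is built by Marshall propargylation, a Cornforth-controlled chloroaldehyde aldol, late alkenylation and Suzuki coupling to the ring-bound iodotrienoate.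

Key step: step 7

Remark (assumption): the vanadium-catalysed epoxidation is taken to follow the syn rule of cyclic homoallylic alcohols, and the contraction to run through trans-bromohydrin salts as for the parent cycloalkene oxides; compounds 1, 11, 20, 24 and 33 are taken as commercial.

Numbering: chain atoms C1–C23 as in the target acyl chain (C1 = ester carbonyl, C23 = terminal methyl); the cyclohexane carbons are ring C1 (CO2H), ring C3 (acyloxy) and ring C4 (OH). TBS = tert-butyldimethylsilyl, TES = triethylsilyl.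

**Part A – cyclohexane core (steps 1–7)**

Step 1
Reactants: 1 methyl (S)-glycidate
Product: 2 methyl (S)-2-hydroxyhex-5-enoate
Conditions: allylMgBr, CuI (10 mol %), THF, −78 → −40 °C; aq. NH4Cl
Reagents that add atoms: allylmagnesium bromide, C=CC[Mg]Br
Why: Copper-catalysed SN2 opening of the glycidate at its unhindered CH2 carbon (organocuprate epoxide opening) should leave the bought C2 stereocentre untouched.

Step 2
Reactants: 2 methyl (S)-2-hydroxyhex-5-enoate
Product: 3 methyl (S)-2-(tert-butyldimethylsilyloxy)hex-5-enoate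
Conditions: TBSCl, imidazole, DMF, rt
Reagents that add atoms: tert-butyldimethylsilyl chloride, CC(C)(C)[Si](C)(C)Cl
Why: Standard silylation of the secondary alcohol; this ether marks the later ring C4 oxygen and makes the aldehyde non-chelating.

Step 3
Reactants: 3 methyl (S)-2-(tert-butyldimethylsilyloxy)hex-5-enoate
Product: 4 (S)-2-(tert-butyldimethylsilyloxy)hex-5-enal
Conditions: i-Bu2AlH (1.1 equiv), CH2Cl2, −78 °C; aq. potassium sodium tartrate
Reagents that add atoms: none
Why: Partial reduction of an α-silyloxy ester should stop at the aldehyde because the tetrahedral aluminium hemiacetal is stable at −78 °C.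

Step 4
Reactants: 4 (S)-2-(tert-butyldimethylsilyloxy)hex-5-enal
Product: 5 (4R,5S)-5-(tert-butyldimethylsilyloxy)nona-1,8-dien-4-ol
Conditions: allylSnBu3, BF3·OEt2, CH2Cl2, −78 °C; aq. KF
Reagents that add atoms: allyltributylstannane, C=CC[Sn](CCCC)(CCCC)CCCC
Why: Lewis acid-promoted allylstannane addition under non-chelating conditions should follow the Felkin–Anh model and give the 4,5-anti alcohol, so the new carbinol centre (4R) is relayed from C5.

Step 5
Reactants: 5 (4R,5S)-5-(tert-butyldimethylsilyloxy)nona-1,8-dien-4-ol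
Product: 6 (1R,7S)-7-(tert-butyldimethylsilyloxy)cyclohept-3-en-1-ol
Conditions: second-generation Grubbs catalyst (H2IMes)(PCy3)Cl2Ru=CHPh (3 mol %), CH2Cl2 (5 mM), 40 °C
Reagents that add atoms: none
Why: Ring-closing metathesis of the 1,8-diene should close the cis-cycloheptene with loss of ethylene and tolerates the free alcohol.

Step 6
Reactants: 6 (1R,7S)-7-(tert-butyldimethylsilyloxy)cyclohept-3-en-1-ol
Product: 7 (1S,3R,4S,7R)-4-(tert-butyldimethylsilyloxy)-8-oxabicyclo[5.1.0]octan-3-ol (all-cis epoxy alcohol)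
Conditions: VO(acac)2 (5 mol %), t-BuOOH (1.5 equiv, decane), CH2Cl2, 0 °C → rt
Reagents that add atoms: tert-butyl hydroperoxide, CC(C)(C)OO
Why: Hydroxyl-directed vanadium-catalysed epoxidation should deliver oxygen to the alkene face syn to the homoallylic OH (and so syn to the cis-OTBS), setting both epoxide carbons from the ring C3 carbinol centre.

Step 7
Reactants: 7 (1S,3R,4S,7R)-4-(tert-butyldimethylsilyloxy)-8-oxabicyclo[5.1.0]octan-3-ol
Product: 10 (1S,3R,4S)-4-(tert-butyldimethylsilyloxy)-3-hydroxycyclohexane-1-carbaldehyde, via bromohydrin magnesium alkoxide 8 (not isolated), via regioisomeric bromohydrin magnesium alkoxide 9 (not isolated)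
Conditions: MgBr2·OEt2 (2 equiv), Et2O, 0 °C → rt; then toluene, 65 °C
Reagents that add atoms: none
Why: MgBr2 opens the cis-epoxide by anti attack of bromide at either epoxide carbon to give the trans-bromohydrin magnesium alkoxides 8 and 9, in which the ring C–C bond on the carbinol carbon lies antiperiplanar to C–Br and migrates with loss of bromide while the carbinol carbon becomes the formyl group (semipinacol stage of a Meinwald-type epoxide-to-aldehyde rearrangement). The closest known reactions are the MgBr2- and LiBr-mediated contractions of cyclohexene oxide to cyclopentanecarbaldehyde and of cycloheptene oxide to cyclohexanecarbaldehyde through trans-halohydrin salts. The six-membered ring is not closed by a cyclization; it is formed from the seven-membered ring by a 1,2-alkyl shift onto the bromine-bearing carbon (ring contraction from seven to six). The new stereocentre, ring C1, is controlled by the epoxide configuration through two inversions (bromide anti to the epoxide oxygen, migrating carbon anti to bromide), so the formyl group should end on the face opposite the former epoxide oxygen, trans to the C3 hydroxyl and the C4 silyloxy group. The step needs alkyl shift rather than hydride shift, which the trans-halohydrin geometry secures because the carbinol hydrogen is syn to the C–Br bond, and it needs no regiocontrol, because migration from 8 or from 9 gives the same aldehyde (the retained epoxide carbon ends 1,3 to the carbinol carbon and 1,4 to the silyloxy carbon in both).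

**Part B – iodotrienoic acid (steps 8–11)**

Step 8
Reactants: 11 prop-2-yn-1-ol
Product: 13 (E)-3-iodo-2-methylprop-2-en-1-ol, via alkenylalane 12 (not isolated)
Conditions: AlMe3 (3 equiv), Cp2ZrCl2 (25 mol %), CH2Cl2, 0 °C → rt; then I2, THF, −30 °C; aq. potassium sodium tartrate
Reagents that add atoms: trimethylaluminium, C[Al](C)C; iodine, II
Why: Negishi carboalumination adds methyl and aluminium syn with methyl on the internal carbon, and iodinolysis of the C–Al bond with retention should give the (E)-iodoalkene.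

Step 9
Reactants: 13 (E)-3-iodo-2-methylprop-2-en-1-ol
Product: 14 (E)-3-iodo-2-methylprop-2-enal
Conditions: TEMPO (10 mol %), PhI(OAc)2 (1.1 equiv), CH2Cl2, rt
Reagents that add atoms: none
Why: Nitroxyl-catalysed oxidation of the allylic alcohol should give the enal without touching the vinyl iodide or the alkene geometry.

Step 10
Reactants: 14 (E)-3-iodo-2-methylprop-2-enal
Product: 15 ethyl (2E,4E,6E)-7-iodo-6-methylhepta-2,4,6-trienoate
Conditions: triethyl 4-phosphonocrotonate, LiN(SiMe3)2, THF, −78 °C; then 14, −78 → 0 °C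
Reagents that add atoms: triethyl 4-phosphonocrotonate, CCOC(=O)/C=C/CP(=O)(OCC)OCC
Why: Vinylogous Horner–Wadsworth–Emmons olefination of the non-enolizable enal should form the new C4=C5 bond mainly E under thermodynamic control of the stabilized phosphonate anion.

Step 11
Reactants: 15 ethyl (2E,4E,6E)-7-iodo-6-methylhepta-2,4,6-trienoate
Product: 16 (2E,4E,6E)-7-iodo-6-methylhepta-2,4,6-trienoic acid
Conditions: LiOH·H2O, THF/MeOH/H2O, rt; then 1 M HCl to pH 3
Reagents that add atoms: lithium hydroxide, [Li+].[OH-]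
Why: Saponification of the ethyl ester; the vinyl iodide and the triene are inert to aqueous hydroxide at room temperature.

**Part C – ring-bound iodotrienoate (steps 12–13)**

Step 12
Reactants: 16 (2E,4E,6E)-7-iodo-6-methylhepta-2,4,6-trienoic acid; 10 (1S,3R,4S)-4-(tert-butyldimethylsilyloxy)-3-hydroxycyclohexane-1-carbaldehyde
Product: 18 (1R,2S,5S)-2-(tert-butyldimethylsilyloxy)-5-formylcyclohexyl (2E,4E,6E)-7-iodo-6-methylhepta-2,4,6-trienoate, via mixed anhydride 17 (not isolated)
Conditions: 16, 2,4,6-trichlorobenzoyl chloride, Et3N, THF, rt; then 10, DMAP, toluene, rt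
Reagents that add atoms: none
Why: Yamaguchi esterification should transfer the trienoyl group through the acylpyridinium ion to the only free hydroxyl (ring C3); the aldehyde α-centre should survive the weakly basic aprotic medium.

Step 13
Reactants: 18 (1R,2S,5S)-2-(tert-butyldimethylsilyloxy)-5-formylcyclohexyl (2E,4E,6E)-7-iodo-6-methylhepta-2,4,6-trienoate
Product: 19 (1S,3R,4S)-4-(tert-butyldimethylsilyloxy)-3-{[(2E,4E,6E)-7-iodo-6-methylhepta-2,4,6-trienoyl]oxy}cyclohexane-1-carboxylic acid
Conditions: NaClO2, NaH2PO4, 2-methyl-2-butene, t-BuOH/H2O, 0 °C → rt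
Reagents that add atoms: sodium chlorite, [Na+].[O-]Cl=O
Why: Pinnick oxidation is chemoselective for the aldehyde in a weakly acidic buffer (no epimerization at ring C1), and the alkene scavenger removes hypochlorous acid before it can attack the iodotriene.

**Part D – C9–C16 methyl ketone (steps 14–23)**

Step 14
Reactants: 20 (S)-but-3-ene-1,2-diol
Product: 21 (S)-3,4-bis(tert-butyldimethylsilyloxy)but-1-ene
Conditions: TBSCl (2.5 equiv), imidazole, DMF, rt
Reagents that add atoms: tert-butyldimethylsilyl chloride, CC(C)(C)[Si](C)(C)Cl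
Why: Exhaustive silylation of the diol; the secondary TBS ether is the lasting protection of the C14 oxygen.

Step 15
Reactants: 21 (S)-3,4-bis(tert-butyldimethylsilyloxy)but-1-ene
Product: 22 (S)-2-(tert-butyldimethylsilyloxy)but-3-en-1-ol
Conditions: HF·pyridine, pyridine, THF, 0 °C
Reagents that add atoms: none
Why: Buffered HF·pyridine should cleave the unhindered primary silyl ether much faster than the secondary one.

Step 16
Reactants: 22 (S)-2-(tert-butyldimethylsilyloxy)but-3-en-1-ol
Product: 23 (S)-2-(tert-butyldimethylsilyloxy)but-3-enal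
Conditions: Dess–Martin periodinane, NaHCO3, CH2Cl2, 0 °C; used at once
Reagents that add atoms: none
Why: Buffered, base-free oxidation should avoid migration of the β,γ-double bond into conjugation and epimerization of the α-silyloxy aldehyde.

Step 17
Reactants: 24 but-3-yn-2-ol
Product: 25 but-3-yn-2-yl methanesulfonate
Conditions: MsCl, Et3N, CH2Cl2, −78 °C
Reagents that add atoms: methanesulfonyl chloride, CS(=O)(=O)Cl
Why: Mesylation at oxygen does not touch the stereocentre.

Step 18
Reactants: 25 but-3-yn-2-yl methanesulfonate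
Product: 26 tributyl(buta-1,2-dien-1-yl)stannane
Conditions: Bu3SnH, LiN(iPr)2, THF, 0 °C; CuBr·SMe2, −78 °C; then 25, −78 °C
Reagents that add atoms: tributyltin hydride, CCCC[SnH](CCCC)CCCC
Why: Anti SN2′ displacement of the propargylic mesylate by the stannylcopper reagent should transfer the central chirality to the allene axis.

Step 19
Reactants: 23 (S)-2-(tert-butyldimethylsilyloxy)but-3-enal; 26 tributyl(buta-1,2-dien-1-yl)stannane (as the single enantiomer that leads to 27)
Product: 27 (3S,4R,5S)-3-(tert-butyldimethylsilyloxy)-5-methylhept-1-en-6-yn-4-ol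
Conditions: BF3·OEt2, CH2Cl2, −78 °C; aq. KF
Reagents that add atoms: none
Why: Marshall propargylation (BF3-promoted anti-SE2′ addition through an open transition state) should give the 12,13-syn homopropargylic alcohol with C12 fixed by the allene axis, matched with the Felkin–Anh preference of the α-silyloxy aldehyde that sets C13 anti to C14.

Step 20
Reactants: 27 (3S,4R,5S)-3-(tert-butyldimethylsilyloxy)-5-methylhept-1-en-6-yn-4-ol
Product: 28 (3S,4R,5S)-3,4-bis(tert-butyldimethylsilyloxy)-5-methylhept-1-en-6-yne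
Conditions: TBSOTf, 2,6-lutidine, CH2Cl2, 0 °C
Reagents that add atoms: tert-butyldimethylsilyl triflate, CC(C)(C)[Si](C)(C)OS(=O)(=O)C(F)(F)F
Why: The silyl triflate silylates the hindered secondary alcohol; two TBS ethers are chosen to survive the later acidic hydrochlorination.

Step 21
Reactants: 28 (3S,4R,5S)-3,4-bis(tert-butyldimethylsilyloxy)-5-methylhept-1-en-6-yne
Product: 30 methyl (4S,5R,6S)-5,6-bis(tert-butyldimethylsilyloxy)-4-methyloct-7-en-2-ynoate, via lithium acetylide 29 (not isolated)
Conditions: n-BuLi, THF, −78 °C; then ClCO2Me, −78 → 0 °C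
Reagents that add atoms: methyl chloroformate, COC(=O)Cl
Why: Deprotonation of the terminal alkyne and C-acylation of the acetylide with the chloroformate give the ynoate.

Step 22
Reactants: 30 methyl (4S,5R,6S)-5,6-bis(tert-butyldimethylsilyloxy)-4-methyloct-7-en-2-ynoate
Product: 31 methyl (2Z,4R,5R,6S)-5,6-bis(tert-butyldimethylsilyloxy)-3-chloro-4-methylocta-2,7-dienoate
Conditions: LiCl (5 equiv), AcOH, MeCN, 80 °C
Reagents that add atoms: lithium chloride, [Li+].[Cl-]
Why: Conjugate hydrochlorination of the ynoate (chloride at the β-carbon, anti protonation of the allenolate) should give the (Z)-β-chloroenoate with chlorine cis to the ester carbon, which is the C10=C11 geometry of the target.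

Step 23
Reactants: 31 methyl (2Z,4R,5R,6S)-5,6-bis(tert-butyldimethylsilyloxy)-3-chloro-4-methylocta-2,7-dienoate
Product: 32 methyl (2Z,4R,5R,6R)-5,6-bis(tert-butyldimethylsilyloxy)-3-chloro-4-methyl-7-oxooct-2-enoate
Conditions: PdCl2 (10 mol %), CuCl (1 equiv), O2 (1 atm), DMF/H2O (7:1), rt
Reagents that add atoms: water, O
Why: Tsuji–Wacker oxidation should convert the only terminal alkene into the methyl ketone by Markovnikov hydroxypalladation; the electron-poor trisubstituted chloroalkene is inert.

**Part E – C17–C19 chloroaldehyde (steps 24–27)**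

Step 24
Reactants: 33 L-serine
Product: 34 (S)-2-chloro-3-hydroxypropanoic acid
Conditions: NaNO2, 6 M HCl, 0 °C → rt
Reagents that add atoms: hydrochloric acid, Cl
Why: Diazotization with carboxylate participation (α-lactone, double inversion) should replace nitrogen by chlorine with net retention.

Step 25
Reactants: 34 (S)-2-chloro-3-hydroxypropanoic acid
Product: 35 methyl (S)-2-chloro-3-hydroxypropanoate
Conditions: MeOH, AcCl (cat., source of HCl), rt
Reagents that add atoms: methanol, CO
Why: Fischer esterification under acid does not enolize the α-chloro centre.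

Step 26
Reactants: 35 methyl (S)-2-chloro-3-hydroxypropanoate
Product: 36 methyl (S)-2-chloro-3-(triethylsilyloxy)propanoate
Conditions: TESCl, imidazole, CH2Cl2, 0 °C
Reagents that add atoms: chlorotriethylsilane, CC[Si](Cl)(CC)CC
Why: Silylation of the primary alcohol under weakly basic conditions; TES is chosen because it can later be removed beside TBS and the silylene.

Step 27
Reactants: 36 methyl (S)-2-chloro-3-(triethylsilyloxy)propanoate
Product: 37 (S)-2-chloro-3-(triethylsilyloxy)propanal
Conditions: i-Bu2AlH (1.05 equiv), CH2Cl2, −78 °C; MeOH, then aq. potassium sodium tartrate; used at once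
Reagents that add atoms: none
Why: Partial reduction of an α-chloro ester stops at the aldehyde stage at −78 °C, and cold neutral work-up keeps the α-chloro centre intact.

**Part F – fragment union and end game (steps 28–39)**

Step 28
Reactants: 32 methyl (2Z,4R,5R,6R)-5,6-bis(tert-butyldimethylsilyloxy)-3-chloro-4-methyl-7-oxooct-2-enoate; 37 (S)-2-chloro-3-(triethylsilyloxy)propanal
Product: 39 methyl (2Z,4R,5R,6R,9R,10S)-5,6-bis(tert-butyldimethylsilyloxy)-3,10-dichloro-9-hydroxy-4-methyl-7-oxo-11-(triethylsilyloxy)undec-2-enoate, via lithium enolate 38 (not isolated)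
Conditions: LiN(iPr)2, THF, −78 °C; then 37, −78 °C, 15 min; aq. NH4Cl at −78 °C
Reagents that add atoms: none
Why: The kinetic methyl-ketone lithium enolate should add to the α-chloroaldehyde anti to chlorine (Cornforth/polar Felkin–Anh aldol addition), forming C16–C17 and setting C17 with the 17,18-anti chlorohydrin relationship.

Step 29
Reactants: 39 methyl (2Z,4R,5R,6R,9R,10S)-5,6-bis(tert-butyldimethylsilyloxy)-3,10-dichloro-9-hydroxy-4-methyl-7-oxo-11-(triethylsilyloxy)undec-2-enoate
Product: 41 methyl (2Z,4R,5R,6S,7S,9R,10S)-5,6-bis(tert-butyldimethylsilyloxy)-3,10-dichloro-7,9-dihydroxy-4-methyl-11-(triethylsilyloxy)undec-2-enoate, via diethylborinate chelate 40 (not isolated)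
Conditions: Et2BOMe, THF/MeOH (4:1), −78 °C; then NaBH4, −78 °C; AcOH, MeOH co-evaporation
Reagents that add atoms: none
Why: Narasaka–Prasad reduction (axial hydride attack on the six-membered boron chelate) should give the 15,17-syn diol.

Step 30
Reactants: 41 methyl (2Z,4R,5R,6S,7S,9R,10S)-5,6-bis(tert-butyldimethylsilyloxy)-3,10-dichloro-7,9-dihydroxy-4-methyl-11-(triethylsilyloxy)undec-2-enoate
Product: 42 di-tert-butylsilylene acetal of 41 (cis-4,6-disubstituted 1,3,2-dioxasilinane across O15 and O17)
Conditions: (t-Bu)2Si(OTf)2, 2,6-lutidine, CH2Cl2, 0 °C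
Reagents that add atoms: di-tert-butylsilyl bis(trifluoromethanesulfonate), CC(C)(C)[Si](OS(=O)(=O)C(F)(F)F)(OS(=O)(=O)C(F)(F)F)C(C)(C)C
Why: The syn-1,3-diol closes readily to the six-membered silylene, which tolerates mild acid and is removed by fluoride at the end.

Step 31
Reactants: 42 di-tert-butylsilylene acetal of 41
Product: 43 C19 primary alcohol (42 without the triethylsilyl group)
Conditions: PPTS (20 mol %), MeOH/CH2Cl2 (1:1), 0 °C
Reagents that add atoms: none
Why: Mild acidic methanolysis should remove the primary TES ether and leave the secondary TBS ethers and the silylene.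

Step 32
Reactants: 43 C19 primary alcohol
Product: 44 C19 aldehyde (α-chloro aldehyde with C18 (Cl) and the C17 oxygen in the silylene)
Conditions: Dess–Martin periodinane, NaHCO3, CH2Cl2, 0 °C; used at once
Reagents that add atoms: none
Why: Buffered Dess–Martin oxidation gives the α-chloro aldehyde without base, so C18 should not epimerize.

Step 33
Reactants: 44 C19 aldehyde
Product: 45 (19S)-allylic alcohol carrying the (20E)-butenyl group (18,19-anti chlorohydrin)
Conditions: 1-butyne, Cp2Zr(H)Cl, CH2Cl2, rt; Me2Zn, toluene, −65 °C; then 44, −65 → 0 °C; aq. NH4Cl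
Reagents that add atoms: 1-butyne, CCC#C
Why: Hydrozirconation of 1-butyne and transmetalation to zinc give an (E)-alkenylzinc that should add only to the aldehyde and anti to the α-chlorine (Cornforth model), setting C19; the methyl ester is not attacked.

Step 34
Reactants: 45 (19S)-allylic alcohol
Product: 47 C19 carbamate (O-carbamoyl derivative of 45), via N-trichloroacetyl carbamate 46 (not isolated)
Conditions: Cl3CC(O)NCO, CH2Cl2, 0 °C; then K2CO3, MeOH, 0 °C
Reagents that add atoms: trichloroacetyl isocyanate, O=C=NC(=O)C(Cl)(Cl)Cl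
Why: The acyl isocyanate carbamoylates the hindered secondary alcohol at once, and brief methanolysis removes the trichloroacetyl group to leave the primary carbamate.

Step 35
Reactants: 47 C19 carbamate
Product: 48 C9 allylic alcohol ((10Z)-3-chloroallylic alcohol)
Conditions: i-Bu2AlH (4 equiv), CH2Cl2, −78 °C; aq. potassium sodium tartrate
Reagents that add atoms: none
Why: The conjugated methyl ester is reduced to the allylic alcohol at −78 °C, while the carbamate is only deprotonated by the excess hydride and should not be reduced at this temperature.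

Step 36
Reactants: 48 C9 allylic alcohol
Product: 49 (10Z)-C9 enal
Conditions: Dess–Martin periodinane, NaHCO3, CH2Cl2, 0 °C
Reagents that add atoms: none
Why: Mild buffered oxidation of the allylic alcohol should keep the (Z)-chloroalkene geometry.

Step 37
Reactants: 49 (10Z)-C9 enal
Product: 50 (8E,10Z)-dienylboronic acid pinacol ester
Conditions: CrCl2 (8 equiv), LiI (4 equiv), Cl2CHB(pin) (2 equiv), THF, rt
Reagents that add atoms: 2-(dichloromethyl)-4,4,5,5-tetramethyl-1,3,2-dioxaborolane, ClC(Cl)B1OC(C)(C)C(C)(C)O1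
Why: Takai–Utimoto boron olefination (addition of the geminal dichromium species, then anti elimination) should give the (E)-alkenylboronate and tolerates the carbamate, vinyl chloride and silyl groups.

Step 38
Reactants: 50 (8E,10Z)-dienylboronic acid pinacol ester; 19 (1S,3R,4S)-4-(tert-butyldimethylsilyloxy)-3-{[(2E,4E,6E)-7-iodo-6-methylhepta-2,4,6-trienoyl]oxy}cyclohexane-1-carboxylic acid
Product: 51 silyl-protected target (13,14-bis-TBS ether, 15,17-di-tert-butylsilylene, ring C4 TBS ether; free CO2H)
Conditions: Pd(PPh3)4 (10 mol %), TlOEt (3.5 equiv), THF/H2O (3:1), rt, dark; then pH 4 buffer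
Reagents that add atoms: none
Why: Suzuki–Miyaura coupling of the alkenylboronate with the alkenyl iodide forms C7–C8 with retention at both sp2 carbons; the thallium base allows room temperature, at which the vinyl chloride does not undergo oxidative addition.

Step 39
Reactants: 51 silyl-protected target
Product: 52 CNP0164989.3 (target)
Conditions: HF·pyridine, pyridine, THF, 0 °C → rt
Reagents that add atoms: none
Why: Buffered fluoride desilylation under weakly acidic conditions should remove the three TBS ethers and the silylene without forming an alkoxide, so the chlorohydrin cannot close to an epoxide and the ring C3 ester should not migrate.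

**Compound list**

1 | methyl (S)-oxirane-2-carboxylate (methyl (S)-glycidate) | COC(=O)[C@@H]1CO1 | starting material
2 | methyl (S)-2-hydroxyhex-5-enoate | COC(=O)[C@@H](O)CCC=C | intermediate
3 | methyl (S)-2-(tert-butyldimethylsilyloxy)hex-5-enoate | COC(=O)[C@@H](O[Si](C)(C)C(C)(C)C)CCC=C | intermediate
4 | (S)-2-(tert-butyldimethylsilyloxy)hex-5-enal | O=C[C@@H](O[Si](C)(C)C(C)(C)C)CCC=C | intermediate
5 | (4R,5S)-5-(tert-butyldimethylsilyloxy)nona-1,8-dien-4-ol | C=CC[C@@H](O)[C@@H](O[Si](C)(C)C(C)(C)C)CCC=C | intermediate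
6 | (1R,7S)-7-(tert-butyldimethylsilyloxy)cyclohept-3-en-1-ol (cis) | O[C@@H]1CC=CCC[C@@H]1O[Si](C)(C)C(C)(C)C | intermediate
7 | (1S,3R,4S,7R)-4-(tert-butyldimethylsilyloxy)-8-oxabicyclo[5.1.0]octan-3-ol (epoxide, OH and OTBS all cis) | O[C@@H]1C[C@@H]2O[C@@H]2CC[C@@H]1O[Si](C)(C)C(C)(C)C | intermediate
8 | trans-bromohydrin bromomagnesium alkoxide (Br on the carbon nearer the free OH, anti to the oxygens) | O[C@@H]1C[C@@H](Br)[C@H](O[Mg]Br)CC[C@@H]1O[Si](C)(C)C(C)(C)C | intermediate
9 | regioisomeric trans-bromohydrin bromomagnesium alkoxide | O[C@@H]1C[C@H](O[Mg]Br)[C@@H](Br)CC[C@@H]1O[Si](C)(C)C(C)(C)C | intermediate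
10 | (1S,3R,4S)-4-(tert-butyldimethylsilyloxy)-3-hydroxycyclohexane-1-carbaldehyde | O[C@@H]1C[C@@H](C=O)CC[C@@H]1O[Si](C)(C)C(C)(C)C | intermediate
11 | prop-2-yn-1-ol | C#CCO | starting material
12 | dimethylaluminium (E)-3-(dimethylalumanyl)-2-methylprop-2-en-1-olate | C[Al](C)OC/C(C)=C/[Al](C)C | intermediate
13 | (E)-3-iodo-2-methylprop-2-en-1-ol | OC/C(C)=C/I | intermediate
14 | (E)-3-iodo-2-methylprop-2-enal | O=C/C(C)=C/I | intermediate
15 | ethyl (2E,4E,6E)-7-iodo-6-methylhepta-2,4,6-trienoate | CCOC(=O)/C=C/C=C/C(C)=C/I | intermediate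
16 | (2E,4E,6E)-7-iodo-6-methylhepta-2,4,6-trienoic acid | OC(=O)/C=C/C=C/C(C)=C/I | intermediate
17 | (2E,4E,6E)-7-iodo-6-methylhepta-2,4,6-trienoic 2,4,6-trichlorobenzoic anhydride | O=C(OC(=O)c1c(Cl)cc(Cl)cc1Cl)/C=C/C=C/C(C)=C/I | intermediate
18 | (1R,2S,5S)-2-(tert-butyldimethylsilyloxy)-5-formylcyclohexyl (2E,4E,6E)-7-iodo-6-methylhepta-2,4,6-trienoate | I/C=C(C)/C=C/C=C/C(=O)O[C@@H]1C[C@@H](C=O)CC[C@@H]1O[Si](C)(C)C(C)(C)C | intermediate
19 | (1S,3R,4S)-4-(tert-butyldimethylsilyloxy)-3-{[(2E,4E,6E)-7-iodo-6-methylhepta-2,4,6-trienoyl]oxy}cyclohexane-1-carboxylic acid | I/C=C(C)/C=C/C=C/C(=O)O[C@@H]1C[C@@H](C(=O)O)CC[C@@H]1O[Si](C)(C)C(C)(C)C | intermediate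
20 | (S)-but-3-ene-1,2-diol | C=C[C@H](O)CO | starting material
21 | (S)-3,4-bis(tert-butyldimethylsilyloxy)but-1-ene | C=C[C@H](O[Si](C)(C)C(C)(C)C)CO[Si](C)(C)C(C)(C)C | intermediate
22 | (S)-2-(tert-butyldimethylsilyloxy)but-3-en-1-ol | C=C[C@H](O[Si](C)(C)C(C)(C)C)CO | intermediate
23 | (S)-2-(tert-butyldimethylsilyloxy)but-3-enal | C=C[C@H](O[Si](C)(C)C(C)(C)C)C=O | intermediate
24 | but-3-yn-2-ol (one enantiomer; the structures do not show the hand of 24–26) | CC(O)C#C | starting material
25 | but-3-yn-2-yl methanesulfonate | CC(OS(C)(=O)=O)C#C | intermediate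
26 | tributyl(buta-1,2-dien-1-yl)stannane | CCCC[Sn](CCCC)(CCCC)C([H])=C=C([H])C | intermediate
27 | (3S,4R,5S)-3-(tert-butyldimethylsilyloxy)-5-methylhept-1-en-6-yn-4-ol (3,4-anti, 4,5-syn) | C=C[C@H](O[Si](C)(C)C(C)(C)C)[C@H](O)[C@@H](C)C#C | intermediate
28 | (3S,4R,5S)-3,4-bis(tert-butyldimethylsilyloxy)-5-methylhept-1-en-6-yne | C=C[C@H](O[Si](C)(C)C(C)(C)C)[C@H](O[Si](C)(C)C(C)(C)C)[C@@H](C)C#C | intermediate
29 | lithium acetylide of 28 | C=C[C@H](O[Si](C)(C)C(C)(C)C)[C@H](O[Si](C)(C)C(C)(C)C)[C@@H](C)C#C[Li] | intermediate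
30 | methyl (4S,5R,6S)-5,6-bis(tert-butyldimethylsilyloxy)-4-methyloct-7-en-2-ynoate | C=C[C@H](O[Si](C)(C)C(C)(C)C)[C@H](O[Si](C)(C)C(C)(C)C)[C@@H](C)C#CC(=O)OC | intermediate
31 | methyl (2Z,4R,5R,6S)-5,6-bis(tert-butyldimethylsilyloxy)-3-chloro-4-methylocta-2,7-dienoate | C=C[C@H](O[Si](C)(C)C(C)(C)C)[C@H](O[Si](C)(C)C(C)(C)C)[C@@H](C)/C(Cl)=C/C(=O)OC | intermediate
32 | methyl (2Z,4R,5R,6R)-5,6-bis(tert-butyldimethylsilyloxy)-3-chloro-4-methyl-7-oxooct-2-enoate (C9–C16 methyl ketone) | CC(=O)[C@H](O[Si](C)(C)C(C)(C)C)[C@H](O[Si](C)(C)C(C)(C)C)[C@@H](C)/C(Cl)=C/C(=O)OC | intermediate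
33 | L-serine | N[C@@H](CO)C(=O)O | starting material
34 | (S)-2-chloro-3-hydroxypropanoic acid | OC[C@H](Cl)C(=O)O | intermediate
35 | methyl (S)-2-chloro-3-hydroxypropanoate | OC[C@H](Cl)C(=O)OC | intermediate
36 | methyl (S)-2-chloro-3-(triethylsilyloxy)propanoate | CC[Si](CC)(CC)OC[C@H](Cl)C(=O)OC | intermediate
37 | (S)-2-chloro-3-(triethylsilyloxy)propanal | CC[Si](CC)(CC)OC[C@H](Cl)C=O | intermediate
38 | lithium enolate of 32 (methyl side) | C=C(O[Li])[C@H](O[Si](C)(C)C(C)(C)C)[C@H](O[Si](C)(C)C(C)(C)C)[C@@H](C)/C(Cl)=C/C(=O)OC | intermediate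
39 | methyl (2Z,4R,5R,6R,9R,10S)-5,6-bis(tert-butyldimethylsilyloxy)-3,10-dichloro-9-hydroxy-4-methyl-7-oxo-11-(triethylsilyloxy)undec-2-enoate (17,18-anti) | CC[Si](CC)(CC)OC[C@H](Cl)[C@H](O)CC(=O)[C@H](O[Si](C)(C)C(C)(C)C)[C@H](O[Si](C)(C)C(C)(C)C)[C@@H](C)/C(Cl)=C/C(=O)OC | intermediate
40 | O17-diethylborinate (boron chelate) of 39 | CC[Si](CC)(CC)OC[C@H](Cl)[C@H](OB(CC)CC)CC(=O)[C@H](O[Si](C)(C)C(C)(C)C)[C@H](O[Si](C)(C)C(C)(C)C)[C@@H](C)/C(Cl)=C/C(=O)OC | intermediate
41 | methyl (2Z,4R,5R,6S,7S,9R,10S)-5,6-bis(tert-butyldimethylsilyloxy)-3,10-dichloro-7,9-dihydroxy-4-methyl-11-(triethylsilyloxy)undec-2-enoate (15,17-syn diol) | CC[Si](CC)(CC)OC[C@H](Cl)[C@H](O)C[C@H](O)[C@H](O[Si](C)(C)C(C)(C)C)[C@H](O[Si](C)(C)C(C)(C)C)[C@@H](C)/C(Cl)=C/C(=O)OC | intermediate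
42 | di-tert-butylsilylene acetal of 41 (O15/O17), configurations as in 41 | CC[Si](CC)(CC)OC[C@H](Cl)[C@H]1C[C@@H]([C@H](O[Si](C)(C)C(C)(C)C)[C@H](O[Si](C)(C)C(C)(C)C)[C@@H](C)/C(Cl)=C/C(=O)OC)O[Si](C(C)(C)C)(C(C)(C)C)O1 | intermediate
43 | C19 primary alcohol (42 without TES) | OC[C@H](Cl)[C@H]1C[C@@H]([C@H](O[Si](C)(C)C(C)(C)C)[C@H](O[Si](C)(C)C(C)(C)C)[C@@H](C)/C(Cl)=C/C(=O)OC)O[Si](C(C)(C)C)(C(C)(C)C)O1 | intermediate
44 | C19 aldehyde (α-chloro aldehyde) | O=C[C@H](Cl)[C@H]1C[C@@H]([C@H](O[Si](C)(C)C(C)(C)C)[C@H](O[Si](C)(C)C(C)(C)C)[C@@H](C)/C(Cl)=C/C(=O)OC)O[Si](C(C)(C)C)(C(C)(C)C)O1 | intermediate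
45 | (19S)-allylic alcohol with (20E)-butenyl group (18,19-anti) | CC/C=C/[C@H](O)[C@H](Cl)[C@H]1C[C@@H]([C@H](O[Si](C)(C)C(C)(C)C)[C@H](O[Si](C)(C)C(C)(C)C)[C@@H](C)/C(Cl)=C/C(=O)OC)O[Si](C(C)(C)C)(C(C)(C)C)O1 | intermediate
46 | N-trichloroacetyl carbamate of 45 | CC/C=C/[C@H](OC(=O)NC(=O)C(Cl)(Cl)Cl)[C@H](Cl)[C@H]1C[C@@H]([C@H](O[Si](C)(C)C(C)(C)C)[C@H](O[Si](C)(C)C(C)(C)C)[C@@H](C)/C(Cl)=C/C(=O)OC)O[Si](C(C)(C)C)(C(C)(C)C)O1 | intermediate
47 | C19 carbamate, C9 methyl ester | CC/C=C/[C@H](OC(N)=O)[C@H](Cl)[C@H]1C[C@@H]([C@H](O[Si](C)(C)C(C)(C)C)[C@H](O[Si](C)(C)C(C)(C)C)[C@@H](C)/C(Cl)=C/C(=O)OC)O[Si](C(C)(C)C)(C(C)(C)C)O1 | intermediate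
48 | C9 allylic alcohol (10Z) | CC/C=C/[C@H](OC(N)=O)[C@H](Cl)[C@H]1C[C@@H]([C@H](O[Si](C)(C)C(C)(C)C)[C@H](O[Si](C)(C)C(C)(C)C)[C@@H](C)/C(Cl)=C/CO)O[Si](C(C)(C)C)(C(C)(C)C)O1 | intermediate
49 | C9 enal (10Z) | CC/C=C/[C@H](OC(N)=O)[C@H](Cl)[C@H]1C[C@@H]([C@H](O[Si](C)(C)C(C)(C)C)[C@H](O[Si](C)(C)C(C)(C)C)[C@@H](C)/C(Cl)=C/C=O)O[Si](C(C)(C)C)(C(C)(C)C)O1 | intermediate
50 | (8E,10Z)-dienylboronic acid pinacol ester | CC/C=C/[C@H](OC(N)=O)[C@H](Cl)[C@H]1C[C@@H]([C@H](O[Si](C)(C)C(C)(C)C)[C@H](O[Si](C)(C)C(C)(C)C)[C@@H](C)/C(Cl)=C/C=C/B2OC(C)(C)C(C)(C)O2)O[Si](C(C)(C)C)(C(C)(C)C)O1 | intermediate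
51 | silyl-protected target (free CO2H) | CC/C=C/[C@H](OC(N)=O)[C@H](Cl)[C@H]1C[C@@H]([C@H](O[Si](C)(C)C(C)(C)C)[C@H](O[Si](C)(C)C(C)(C)C)[C@@H](C)/C(Cl)=C/C=C/C=C(C)/C=C/C=C/C(=O)O[C@@H]2C[C@@H](C(=O)O)CC[C@@H]2O[Si](C)(C)C(C)(C)C)O[Si](C(C)(C)C)(C(C)(C)C)O1 | intermediate
52 | CNP0164989.3 | CC/C=C/[C@H](OC(N)=O)[C@H](Cl)[C@H](O)C[C@H](O)[C@H](O)[C@H](O)[C@@H](C)/C(Cl)=C/C=C/C=C(C)/C=C/C=C/C(=O)O[C@@H]1C[C@@H](C(=O)O)CC[C@@H]1O | target

**Summary**

Total step count: 39.
Longest linear sequence: 20 steps (from 20 through steps 14–16, 19–23 and 28–39).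

Steps most likely to fail:

1. Step 7 (key step). The bromohydrin magnesium alkoxides may leave by other paths: hydride shift to the cycloheptanone, transannular displacement of bromide by the free hydroxyl to a bridged ether, or epimerization of the product aldehyde followed by lactol closure onto the cis hydroxyl. Fallback, from 6 back to 10: the hydroxyl of 6 is capped (TESCl, imidazole) to give cis-(1R,7S)-1-(triethylsilyloxy)-7-(tert-butyldimethylsilyloxy)cyclohept-3-ene F1. Oxidative rearrangement of the alkene with Tl(NO3)3·3H2O in MeOH/HC(OMe)3 (the known contraction of cycloheptene to the cyclohexanecarbaldehyde acetal) should then give (1S,3R,4S)-4-(tert-butyldimethylsilyloxy)-3-(triethylsilyloxy)cyclohexane-1-carbaldehyde dimethyl acetal F2. Here the thallium electrophile adds anti to the two silyloxy groups, methanol adds anti to it, and the ring bond migrates with inversion at the thallium-bearing carbon, so the acetal carbon is again trans to both oxygens and both regiochemical modes converge. Aqueous acetic acid in THF then cleaves the acetal and the TES ether to return 10.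

2. Step 33. Facial selectivity at C19 may be poor because the β-silyloxy substituent opposes the Cornforth preference of the α-chloro centre, and the α-chloro aldehyde may epimerize at C18 or eliminate during the addition. Fallback, from 44 back to 45: the source of stereocontrol is changed from substrate to catalyst. 1-Butyne is hydroborated with dicyclohexylborane, transmetalated with Et2Zn and added to 44 in the presence of (−)-3-exo-morpholinoisoborneol (5 mol %, amino alcohol-catalysed asymmetric alkenylzinc addition), which should deliver the alkenyl group to the Si face of the aldehyde and give 45; no new compound is made (F0).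

3. Step 22. Chloride addition at the hindered β-carbon may be slow in hot acetic acid, with loss of the silyl ethers in competition. Fallback, from 28 back to 31 (steps 21 and 22 replaced): palladium-catalysed chlorocarbonylation of the terminal alkyne (PdCl2 (5 mol %), CuCl2 (3 equiv), CO (1 atm), MeOH/benzene, rt) should form the (Z)-3-chloroacrylate 31 in one operation by chloropalladation and methoxycarbonylation, without acid or heat; no new compound is made (F0).

**Further compounds**

F1 | step 7 | cis-(1R,7S)-1-(triethylsilyloxy)-7-(tert-butyldimethylsilyloxy)cyclohept-3-ene | CC[Si](CC)(CC)O[C@@H]1CC=CCC[C@@H]1O[Si](C)(C)C(C)(C)C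
F2 | step 7 | (1S,3R,4S)-4-(tert-butyldimethylsilyloxy)-3-(triethylsilyloxy)cyclohexane-1-carbaldehyde dimethyl acetal | CC[Si](CC)(CC)O[C@@H]1C[C@@H](C(OC)OC)CC[C@@H]1O[Si](C)(C)C(C)(C)C
F0 | step 33 | none | none
F0 | step 22 | none | none
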